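**Retrosynthetic overview**

1. The target is (12Z)-6α-acetoxylabda-12,14-diene-7β,8α-diol. The route rests on ring B, where the oxygenated C7 is bonded to C8, a tertiary carbinol carrying the C17 methyl; with C7 at the ketone level this C7(=O)–C8(OH)(CH3) unit is an α-ketol.
2. Key disconnection C8–C9: the 7-oxo-8α-hydroxy-8β-methyl decalin comes from a 7α-acetyl-7β-hydroxy trans-hydrindane by a 1,2-shift of C9 from C7 to the acetyl carbon (ring B five → six). The C6 oxygen, the acetate and the 7β-OH follow by enolate hydroxylation, acylation and ketone reduction.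
3. The (12Z)-diene is completed on the hydrindanone before the acetyl carbinol is made (C12 aldehyde → Z-iodoalkene → Stille vinylation), because a C12 carbonyl would be trapped as a five-ring lactol by O7 or O8 once either hydroxyl exists.
4. The hydrindanone comes from the bicyclic enone by aldol alkylidenation at C9 and hydrogenation (sets C5 and C9). The enone comes from asymmetric decarboxylative allylation (sets C10), Wacker oxidation and aldol cyclisation.
5. Ring order: ring A (from the cyclohexanone), five-membered ring B (step 4), six-membered ring B by enlargement (step 13).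

Key step: step 13

Remark: labdane numbering is used for all bicyclic compounds (in the hydrindanes the five-membered ring is C5–C6–C7–C9–C10 and the acetyl carbons are C8/C17), β is the face of the C10 methyl, and the (R)-PHOX ligand is assumed to give (R)-4 because the (S)-ligand gives the (S)-ketone in this series.

**Route**

Step 1
Reactants: 1 2,2,6-trimethylcyclohexanone; 2 allyl chloroformate
Product: 3 allyl 2,6,6-trimethylcyclohex-1-en-1-yl carbonate
Conditions: LiHMDS, THF, 0 °C; then 2, −78 °C → rt
Reagents that add atoms: allyl chloroformate (2), C=CCOC(Cl)=O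
Why: The ketone has one enolisable position, and its hindered tetrasubstituted lithium enolate is acylated on oxygen by the hard chloroformate (enol carbonate formation), which also erases the racemic stereocentre.

Step 2
Reactants: 3 allyl enol carbonate
Product: 4 (R)-2-allyl-2,6,6-trimethylcyclohexan-1-one
Conditions: Pd2(dba)3 (cat.), (R)-t-BuPHOX (cat.), THF, 25 °C
Reagents that add atoms: none
Why: Pd-catalysed decarboxylative asymmetric allylic alkylation (Tsuji allylation with a PHOX ligand) recombines the Pd-allyl cation with the enolate at its tetrasubstituted carbon, the ligand choosing the enolate face and so setting the C10 quaternary centre.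

Step 3
Reactants: 4 (R)-allyl ketone
Product: 5 (R)-2,2,6-trimethyl-6-(2-oxopropyl)cyclohexan-1-one
Conditions: PdCl2 (cat.), Cu(OAc)2·H2O (cat.), O2 (1 atm), DMA/H2O, rt
Reagents that add atoms: water, O
Why: Tsuji–Wacker oxidation converts the terminal alkene into the methyl ketone by Markovnikov hydroxypalladation and leaves the quaternary centre untouched.

Step 4
Reactants: 5 1,4-diketone
Product: 6 (7aR)-4,4,7a-trimethyl-1,4,5,6,7,7a-hexahydro-2H-inden-2-one (hydrind-5-en-7-one in labdane numbering)
Conditions: KOH, xylenes, 110 °C (Dean–Stark)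
Reagents that add atoms: none
Why: Intramolecular aldol condensation of the 1,4-diketone (methyl ketone enolate onto the ring carbonyl, then dehydration) closes the five-membered ring as the conjugated enone, and C10 cannot epimerise.

Step 5
Reactants: 6 bicyclic enone; 7 (tert-butyldimethylsilyloxy)acetaldehyde
Product: 8 9-[2-(tert-butyldimethylsilyloxy)-1-hydroxyethyl] enone (mixture at C9 and C11)
Conditions: LDA, THF, −78 °C; then 7, −78 °C; aq. NH4Cl
Reagents that add atoms: (tert-butyldimethylsilyloxy)acetaldehyde (7), CC(C)(C)[Si](C)(C)OCC=O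
Why: Directed aldol addition works here because the enone has no γ-hydrogens (C4 and C10 are quaternary), so LDA forms only the cross-conjugated C9 enolate; the two new centres are removed in step 6.

Step 6
Reactants: 8 aldol adduct
Product: 10 9-[2-(tert-butyldimethylsilyloxy)ethylidene]hydrind-5-en-7-one (C9=C11 geometry not defined), via C11 mesylate 9 (not isolated)
Conditions: MsCl, Et3N, CH2Cl2, 0 °C; then DBU, rt
Reagents that add atoms: none
Why: Mesylation of the β-hydroxy ketone and E1cB elimination with DBU complete the aldol condensation to the exocyclic C9=C11 enone, and either alkene geometry serves.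

Step 7
Reactants: 10 cross-conjugated dienone
Product: 11 9β-[2-(tert-butyldimethylsilyloxy)ethyl]-4,4,10-trimethyl-trans-hydrindan-7-one (5α-H, 9α-H, 10β-CH3)
Conditions: H2 (4 atm), 10% Pd/C, EtOAc, rt
Reagents that add atoms: none
Why: Heterogeneous catalytic hydrogenation should deliver hydrogen to both C=C bonds from the α face, away from the axial 10β-methyl (and, at C5, the axial 4β-methyl), which sets 9α-H (chain β) and 5α-H (trans fusion) while ketone and silyl ether survive.

Step 8
Reactants: 11 silyl ether ketone
Product: 12 9β-(2-hydroxyethyl)-trans-hydrindan-7-one (may sit partly as its cyclic hemiketal)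
Conditions: HF·pyridine, pyridine, THF, 0 °C → rt
Reagents that add atoms: none
Why: Buffered fluoride cleavage of the primary silyl ether is non-basic, so the C9 centre next to the ketone is not disturbed.

Step 9
Reactants: 12 keto alcohol
Product: 13 9β-(2-oxoethyl)-trans-hydrindan-7-one (C12 aldehyde)
Conditions: Dess–Martin periodinane, NaHCO3, CH2Cl2, 0 °C → rt
Reagents that add atoms: none
Why: Dess–Martin oxidation takes the primary alcohol (through its open form) to the aldehyde under buffered conditions that avoid enolisation at C9 and C11.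

Step 10
Reactants: 13 keto aldehyde; 14 ethyltriphenylphosphonium iodide
Product: 15 9β-[(2Z)-3-iodobut-2-en-1-yl]-trans-hydrindan-7-one
Conditions: 14, n-BuLi, THF, rt; I2, −78 °C; NaHMDS, −20 °C; then 13, −78 → −20 °C
Reagents that add atoms: ethyltriphenylphosphonium iodide (14), CC[P+](c1ccccc1)(c1ccccc1)c1ccccc1.[I-]; iodine, II
Why: Wittig olefination with the α-iodo ylide (Stork–Zhao-type iodoalkylidenation) is chemoselective for the aldehyde over the hindered ketone at −78 °C and kinetically gives the (Z)-iodoalkene, iodine cis to C11.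

Step 11
Reactants: 15 (Z)-iodoalkene; 16 tributyl(vinyl)stannane
Product: 17 9β-[(2Z)-3-methylpenta-2,4-dien-1-yl]-trans-hydrindan-7-one
Conditions: 16, Pd2(dba)3 (cat.), AsPh3, CuI (cat.), NMP, rt → 40 °C
Reagents that add atoms: tributyl(vinyl)stannane (16), C=C[Sn](CCCC)(CCCC)CCCC
Why: Stille coupling proceeds with retention at the alkenyl carbon under neutral conditions, so the vinyl group ends cis to C11 and the (12Z)-diene is complete.

Step 12
Reactants: 17 dienyl ketone; 18 ethyl vinyl ether
Product: 20 7α-acetyl-7β-hydroxy-9β-[(2Z)-3-methylpenta-2,4-dien-1-yl]-trans-hydrindane, via ethoxyvinyl carbinol 19 (not isolated)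
Conditions: 18, t-BuLi, THF, −78 → 0 °C; then 17, −78 °C; then 0.5 M HCl, THF, 0 °C
Reagents that add atoms: ethyl vinyl ether (18), C=COCC; water, O
Why: 1,2-Addition of the acyl-anion equivalent 1-ethoxyvinyllithium should occur from the α face, opposite the 10β-methyl and the adjacent 9β-chain, setting 7β-OH/7α-carbon, and brief dilute-acid hydrolysis of the enol ether unmasks the methyl ketone without touching the diene.

Step 13
Reactants: 20 7α-acetyl-7β-hydroxy hydrindane
Product: 21 (12Z)-8α-hydroxylabda-12,14-dien-7-one
Conditions: KOH (0.3 equiv), degassed MeOH, 25–45 °C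
Reagents that add atoms: none
Why: Hydroxide reversibly forms the C7 potassium alkoxide, and with the C7–O⁻ and acetyl C=O dipoles opposed (anti) the C7–C9 bond lies parallel to the carbonyl π* and shifts suprafacially onto the acetyl carbon while C7 becomes the ketone; this is an α-ketol (acyloin) rearrangement of the kind known as base-induced D-homoannulation of 17-hydroxy-20-oxo steroids. Ring B is not closed from a chain but enlarged: the 1,2-shift inserts C8 between C7 and C9 (new C8–C9 bond), and loss of trans-hydrindane strain should make the shift effectively irreversible at this temperature. The new stereocentre C8 follows from the 7β-O/7α-acetyl configuration combined with the anti alignment, which turns the carbonyl oxygen to the α face and the methyl to the β face as C9 arrives (8α-OH, 8β-CH3); C9 migrates with retention and C5/C10 are untouched. The step needs C9 rather than C6 to migrate, which the substrate should favour because C9 is the more substituted, electron-richer terminus and its departure relieves crowding between the C7 quaternary centre, the C9 chain and C10. A non-chelating potassium counter-ion in methanol is chosen to hold the anti alignment (a chelating Lewis acid would lead to the C8 epimer), and the mild temperature keeps the outcome kinetic.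

Step 14
Reactants: 21 8α-hydroxy-7-ketone
Product: 22 (12Z)-6α,8α-dihydroxylabda-12,14-dien-7-one
Conditions: KHMDS (2.3 equiv), THF, −78 °C; then 2-(phenylsulfonyl)-3-phenyloxaziridine, −78 °C; AcOH
Reagents that add atoms: 2-(phenylsulfonyl)-3-phenyloxaziridine, O=S(=O)(c1ccccc1)N1OC1c1ccccc1
Why: Enolate oxidation with a sulfonyloxaziridine (Davis hydroxylation) can occur only at C6 because C8 is quaternary, and the alkoxide–enolate dianion should be oxygenated from the α face since the axial 4β-, 8β- and 10β-methyl groups screen the β face, giving the equatorial 6α-OH.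

Step 15
Reactants: 22 6α,8α-diol ketone
Product: 23 (12Z)-6α-acetoxy-8α-hydroxylabda-12,14-dien-7-one
Conditions: Ac2O, DMAP (cat.), pyridine, CH2Cl2, 0 °C → rt
Reagents that add atoms: acetic anhydride, CC(=O)OC(C)=O
Why: DMAP-catalysed acylation esterifies the secondary 6-OH while the tertiary 8-OH stays free.

Step 16
Reactants: 23 6α-acetoxy ketone
Product: 24 (12Z)-6α-acetoxylabda-12,14-diene-7β,8α-diol (CNP0138393.1)
Conditions: NaBH4, CeCl3·7H2O, MeOH, −40 °C; AcOH
Reagents that add atoms: none
Why: Luche-type borohydride reduction should deliver hydride axially from the α face (the β face is screened by the axial 8β-methyl) to give the equatorial 7β-alcohol, and low temperature with an acidic quench suppresses 6→7 acetyl migration.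

**Compound list**

1 | 2,2,6-trimethylcyclohexanone (racemic) | CC1CCCC(C)(C)C1=O | starting material
2 | allyl chloroformate | C=CCOC(Cl)=O | starting material
3 | allyl 2,6,6-trimethylcyclohex-1-en-1-yl carbonate | C=CCOC(=O)OC1=C(C)CCCC1(C)C | intermediate
4 | (R)-2-allyl-2,6,6-trimethylcyclohexan-1-one | C=CC[C@@]1(C)CCCC(C)(C)C1=O | intermediate
5 | (R)-2,2,6-trimethyl-6-(2-oxopropyl)cyclohexan-1-one | CC(=O)C[C@@]1(C)CCCC(C)(C)C1=O | intermediate
6 | (7aR)-4,4,7a-trimethyl-1,4,5,6,7,7a-hexahydro-2H-inden-2-one | O=C1C=C2C(C)(C)CCC[C@]2(C)C1 | intermediate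
7 | (tert-butyldimethylsilyloxy)acetaldehyde | CC(C)(C)[Si](C)(C)OCC=O | starting material
8 | 9-[2-(tert-butyldimethylsilyloxy)-1-hydroxyethyl] derivative of 6 (mixture at C9, C11) | CC(C)(C)[Si](C)(C)OCC(O)C1C(=O)C=C2C(C)(C)CCC[C@@]21C | intermediate
9 | C11 methanesulfonate of 8 | CC(C)(C)[Si](C)(C)OCC(OS(C)(=O)=O)C1C(=O)C=C2C(C)(C)CCC[C@@]21C | intermediate (not isolated)
10 | 9-[2-(tert-butyldimethylsilyloxy)ethylidene]-4,4,10-trimethylhydrind-5-en-7-one | CC(C)(C)[Si](C)(C)OCC=C1C(=O)C=C2C(C)(C)CCC[C@@]21C | intermediate
11 | 9β-[2-(tert-butyldimethylsilyloxy)ethyl]-4,4,10-trimethyl-trans-hydrindan-7-one | CC(C)(C)[Si](C)(C)OCC[C@H]1C(=O)C[C@H]2C(C)(C)CCC[C@@]21C | intermediate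
12 | 9β-(2-hydroxyethyl)-4,4,10-trimethyl-trans-hydrindan-7-one | OCC[C@H]1C(=O)C[C@H]2C(C)(C)CCC[C@@]21C | intermediate
13 | 9β-(2-oxoethyl)-4,4,10-trimethyl-trans-hydrindan-7-one | O=CC[C@H]1C(=O)C[C@H]2C(C)(C)CCC[C@@]21C | intermediate
14 | ethyltriphenylphosphonium iodide | CC[P+](c1ccccc1)(c1ccccc1)c1ccccc1.[I-] | starting material
15 | 9β-[(2Z)-3-iodobut-2-en-1-yl]-4,4,10-trimethyl-trans-hydrindan-7-one | I/C(C)=C\C[C@H]1C(=O)C[C@H]2C(C)(C)CCC[C@@]21C | intermediate
16 | tributyl(vinyl)stannane | C=C[Sn](CCCC)(CCCC)CCCC | starting material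
17 | 9β-[(2Z)-3-methylpenta-2,4-dien-1-yl]-4,4,10-trimethyl-trans-hydrindan-7-one | C=C/C(C)=C\C[C@H]1C(=O)C[C@H]2C(C)(C)CCC[C@@]21C | intermediate
18 | ethyl vinyl ether | C=COCC | starting material
19 | 7α-(1-ethoxyvinyl)-7β-hydroxy adduct of 17 | C=C/C(C)=C\C[C@H]1[C@](O)(C(=C)OCC)C[C@H]2C(C)(C)CCC[C@@]21C | intermediate (not isolated)
20 | 7α-acetyl-7β-hydroxy-9β-[(2Z)-3-methylpenta-2,4-dien-1-yl]-4,4,10-trimethyl-trans-hydrindane | C=C/C(C)=C\C[C@H]1[C@](O)(C(C)=O)C[C@H]2C(C)(C)CCC[C@@]21C | intermediate
21 | (12Z)-8α-hydroxylabda-12,14-dien-7-one | C=C/C(C)=C\C[C@H]1[C@](C)(O)C(=O)C[C@H]2C(C)(C)CCC[C@@]21C | intermediate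
22 | (12Z)-6α,8α-dihydroxylabda-12,14-dien-7-one | C=C/C(C)=C\C[C@H]1[C@](C)(O)C(=O)[C@H](O)[C@H]2C(C)(C)CCC[C@@]21C | intermediate
23 | (12Z)-6α-acetoxy-8α-hydroxylabda-12,14-dien-7-one | C=C/C(C)=C\C[C@H]1[C@](C)(O)C(=O)[C@H](OC(C)=O)[C@H]2C(C)(C)CCC[C@@]21C | intermediate
24 | (12Z)-6α-acetoxylabda-12,14-diene-7β,8α-diol | C=C/C(C)=C\C[C@H]1[C@](C)(O)[C@@H](O)[C@H](OC(C)=O)[C@H]2C(C)(C)CCC[C@@]21C | target

**Step count and risks**

Total step count: 16. Longest linear sequence: 16 steps (from 1).

Steps most likely to fail:

Step 13. The C7–C6 bond may shift in place of C7–C9, or the shift may run through the syn rotamer or equilibrate, because the wanted path builds the axial 8β-methyl next to the 10β-methyl. The fallback makes the C7-epimeric ketol and rearranges it under chelation, where the syn arrangement turns the acetyl methyl away from C9 and the more substituted carbon should migrate to the same C8 configuration. Setting out from 17, van Leusen reductive cyanation (TosMIC, t-BuOK, DME/EtOH) would give the 7-carbonitrile F1 (both C7 epimers serve). Methyllithium addition and acidic hydrolysis of the imine would give the 7-acetyl hydrindane F2. Hydroxylation of its more substituted potassium enolate with O2 and P(OEt)3 (t-BuOK, DMF/t-BuOH, −20 °C), oxygen entering from the open α face, would give the 7α-hydroxy-7β-acetyl ketol F3. Heating F3 with Al(O-t-Bu)3 in toluene should then give the ring-enlarged ketol, and the route is rejoined at 21.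

Step 7. The C5=C6 bond lies between two quaternary carbons and may be saturated slowly, so that prolonged exposure causes hydrogenolysis of the allylic C12–O bond or erodes face selectivity at C5.

Step 10. The iodo ylide may give poor Z/E control or decompose before it reacts with the enolisable keto aldehyde. The fallback sets the geometry by catalyst-controlled sequential coupling. Setting out from 13, dibromo-olefination (CBr4, PPh3, CH2Cl2, 0 °C) would give the 1,1-dibromoalkene F4. Trans-selective Negishi monomethylation (MeZnCl, PdCl2(DPEphos), THF) replaces the bromine trans to C11 and would give the (Z)-3-bromobut-2-enyl ketone F5. Stille coupling of F5 with 16 (Pd(t-Bu3P)2, CsF, dioxane) proceeds with retention, and the route is rejoined at 17.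

**Further compounds**

F1 | step 13 | 7-cyano-9β-[(2Z)-3-methylpenta-2,4-dien-1-yl]-4,4,10-trimethyl-trans-hydrindane (C7 epimers) | C=C/C(C)=C\C[C@H]1C(C#N)C[C@H]2C(C)(C)CCC[C@@]21C
F2 | step 13 | 7-acetyl-9β-[(2Z)-3-methylpenta-2,4-dien-1-yl]-4,4,10-trimethyl-trans-hydrindane (C7 epimers) | C=C/C(C)=C\C[C@H]1C(C(C)=O)C[C@H]2C(C)(C)CCC[C@@]21C
F3 | step 13 | 7β-acetyl-7α-hydroxy-9β-[(2Z)-3-methylpenta-2,4-dien-1-yl]-4,4,10-trimethyl-trans-hydrindane | C=C/C(C)=C\C[C@H]1[C@@](O)(C(C)=O)C[C@H]2C(C)(C)CCC[C@@]21C
F4 | step 10 | 9β-(3,3-dibromoprop-2-en-1-yl)-4,4,10-trimethyl-trans-hydrindan-7-one | BrC(Br)=CC[C@H]1C(=O)C[C@H]2C(C)(C)CCC[C@@]21C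
F5 | step 10 | 9β-[(2Z)-3-bromobut-2-en-1-yl]-4,4,10-trimethyl-trans-hydrindan-7-one | Br/C(C)=C\C[C@H]1C(=O)C[C@H]2C(C)(C)CCC[C@@]21C
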